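**Retrosynthetic overview**
1. The C1 ketone comes from a C1 allylic alcohol; the ten-membered carbocycle is closed last by an intramolecular Nozaki–Hiyama–Kishi coupling of a C1 aldehyde onto the C10 vinyl iodide.
2. The seco-aldehyde comes from a trans γ-lactone carrying the O9 angelate; that lactone arises by six-to-five-membered translactonisation, which also frees O9–H for acylation.
3. The C6–C7 bond is made by Zn-Barbier allylation of epoxy aldehyde fragment A (C1–C6) with bromomethyl dihydropyranone fragment B (C7–C14, C11–C13).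
4. Fragment A comes from but-3-yn-1-ol (carboalumination/ethylene oxide, Shi epoxidation); fragment B from racemic butadiene monoxide (Pd-catalysed asymmetric etherification, chelation-controlled vinylation, RCM).
5. Ring order: oxirane (in A) and six-membered lactone (in B), then the γ-butyrolactone, then the ten-membered ring.

**Assumptions**
- Atom labels follow germacranolide numbering: C1 ketone, C3/C4 epoxide (C15 methyl on C4), C6 lactone carbinol, C7, C8 (OH), C9 (angelate), C10=C14, C11=C13, C12 lactone carbonyl. The target is (3R,4R,6R,7R,8S,9S).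
- The (R,R)-DACH-phenyl Trost ligand is taken as the enantiomer that gives the (2S)-ether in step 7; if the sense is opposite, the (S,S)-ligand is used.

**Route**

Step 1
Reactants: 1 but-3-yn-1-ol
Product: 2 tert-butyl(but-3-yn-1-yloxy)dimethylsilane
Conditions: TBSCl, imidazole, DMF, 0 °C to rt
Reagents that add atoms: tert-butyldimethylsilyl chloride CC(C)(C)[Si](C)(C)Cl
Why: Imidazole-mediated silylation masks the hydroxyl for the organoaluminium chemistry that follows; no stereocentre is formed.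

Step 2
Reactants: 2 tert-butyl(but-3-yn-1-yloxy)dimethylsilane
Product: 5 (3E)-6-[(tert-butyldimethylsilyl)oxy]-4-methylhex-3-en-1-ol, via alkenyldimethylalane 3 (not isolated), via lithium alkenylaluminate 4 (not isolated)
Conditions: Me3Al (2.5 equiv), Cp2ZrCl2 (0.25 equiv), CH2Cl2, 0 °C to rt; then n-BuLi, THF/hexane, −78 °C; ethylene oxide, −78 to 0 °C; aq. KNaC4H4O6 work-up
Reagents that add atoms: trimethylaluminium C[Al](C)C; ethylene oxide C1CO1
Why: Negishi zirconium-catalysed carboalumination adds methyl and aluminium syn across the terminal alkyne, and the derived aluminate opens ethylene oxide with retention, which fixes the (E)-trisubstituted C3=C4 alkene and installs C1–C2.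

Step 3
Reactants: 5 (3E)-6-[(tert-butyldimethylsilyl)oxy]-4-methylhex-3-en-1-ol
Product: 6 tert-butyl{[(3E)-6-[(4-methoxyphenyl)methoxy]-3-methylhex-3-en-1-yl]oxy}dimethylsilane
Conditions: NaH, 4-methoxybenzyl chloride, Bu4NI (cat.), THF, 0 °C to rt
Reagents that add atoms: 4-methoxybenzyl chloride COc1ccc(CCl)cc1
Why: Williamson etherification protects the future C1 hydroxyl as a PMB ether that is orthogonal to the TBS ether; no stereocentre is formed.

Step 4
Reactants: 6 tert-butyl{[(3E)-6-[(4-methoxyphenyl)methoxy]-3-methylhex-3-en-1-yl]oxy}dimethylsilane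
Product: 7 tert-butyl{2-[(2R,3R)-3-{2-[(4-methoxyphenyl)methoxy]ethyl}-2-methyloxiran-2-yl]ethoxy}dimethylsilane
Conditions: D-fructose-derived Shi ketone (30 mol%), Oxone (2KHSO5·KHSO4·K2SO4), K2CO3, Bu4NHSO4, MeCN/CH2(OMe)2/aq. Na2B4O7 buffer, 0 °C
Reagents that add atoms: potassium peroxymonosulfate [K+].[O-]S(=O)(=O)OO
Why: Shi asymmetric epoxidation through the spiro dioxirane transition state gives the (R,R)-epoxide from the (E)-trisubstituted alkene under reagent control, setting C3 and C4.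

Step 5
Reactants: 7 tert-butyl{2-[(2R,3R)-3-{2-[(4-methoxyphenyl)methoxy]ethyl}-2-methyloxiran-2-yl]ethoxy}dimethylsilane
Product: 8 2-[(2R,3R)-3-{2-[(4-methoxyphenyl)methoxy]ethyl}-2-methyloxiran-2-yl]ethan-1-ol
Conditions: Bu4NF, THF, 0 °C to rt
Reagents that add atoms: none
Why: Fluoride-mediated desilylation frees the C6 hydroxyl without touching the PMB ether or the epoxide; the stereocentres are unaffected.

Step 6
Reactants: 8 2-[(2R,3R)-3-{2-[(4-methoxyphenyl)methoxy]ethyl}-2-methyloxiran-2-yl]ethan-1-ol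
Product: 9 2-[(2R,3R)-3-{2-[(4-methoxyphenyl)methoxy]ethyl}-2-methyloxiran-2-yl]acetaldehyde (fragment A)
Conditions: Dess–Martin periodinane, NaHCO3, CH2Cl2, 0 °C; crude aldehyde used at once
Reagents that add atoms: none
Why: Buffered Dess–Martin oxidation gives the β,γ-epoxy aldehyde under non-basic conditions, so β-elimination of the epoxide is avoided.

Step 7
Reactants: 10 2-ethenyloxirane (racemic); 11 (4-methoxyphenyl)methanol
Product: 12 (2S)-2-[(4-methoxyphenyl)methoxy]but-3-en-1-ol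
Conditions: Pd2(dba)3·CHCl3 (1 mol%), (R,R)-DACH-phenyl Trost ligand (3 mol%), Et3B (1 mol%), CH2Cl2, rt
Reagents that add atoms: none
Why: Tsuji–Trost allylic etherification run as a dynamic kinetic asymmetric transformation funnels both epoxide enantiomers through interconverting π-allyl palladium complexes, and boron-assisted delivery of the alcohol to the branched terminus sets C8 as (S).

Step 8
Reactants: 12 (2S)-2-[(4-methoxyphenyl)methoxy]but-3-en-1-ol
Product: 13 (2S)-2-[(4-methoxyphenyl)methoxy]but-3-enal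
Conditions: Dess–Martin periodinane, NaHCO3, CH2Cl2, 0 °C; crude aldehyde used at once at low temperature
Reagents that add atoms: none
Why: Neutral Dess–Martin oxidation gives the configurationally labile α-alkoxy aldehyde without epimerisation or migration of the double bond.

Step 9
Reactants: 13 (2S)-2-[(4-methoxyphenyl)methoxy]but-3-enal
Product: 14 (3R,4S)-4-[(4-methoxyphenyl)methoxy]-2-(trimethylsilyl)hexa-1,5-dien-3-ol
Conditions: MgBr2·OEt2 (2 equiv), CH2Cl2, −78 °C; then CH2=C(SiMe3)MgBr (from CH2=C(SiMe3)Br and Mg, THF), −78 to −40 °C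
Reagents that add atoms: [1-(trimethylsilyl)ethenyl]magnesium bromide C=C([Mg]Br)[Si](C)(C)C
Why: Cram-chelate-controlled Grignard addition to the magnesium chelate of the α-PMB-oxy aldehyde delivers the vinyl group anti to the C8 vinyl substituent, setting C9 syn to C8.

Step 10
Reactants: 14 (3R,4S)-4-[(4-methoxyphenyl)methoxy]-2-(trimethylsilyl)hexa-1,5-dien-3-ol
Product: 15 (3R,4S)-2-iodo-4-[(4-methoxyphenyl)methoxy]hexa-1,5-dien-3-ol
Conditions: N-iodosuccinimide, MeCN/ClCH2CN 4:1, 0 °C, dark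
Reagents that add atoms: N-iodosuccinimide O=C1CCC(=O)N1I
Why: Iododesilylation (ipso substitution through the β-silyl cation) converts the vinylsilane into the C10 vinyl iodide faster than the unactivated terminal alkene can react; stereocentres are untouched.

Step 11
Reactants: 15 (3R,4S)-2-iodo-4-[(4-methoxyphenyl)methoxy]hexa-1,5-dien-3-ol; 16 2-(bromomethyl)prop-2-enoic acid
Product: 17 (3R,4S)-2-iodo-4-[(4-methoxyphenyl)methoxy]hexa-1,5-dien-3-yl 2-(bromomethyl)prop-2-enoate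
Conditions: DCC, DMAP (5 mol%), CH2Cl2, 0 °C
Reagents that add atoms: none
Why: Steglich esterification acylates O9 with the C11–C13 unit at low temperature and low DMAP loading so that the allylic bromide survives.

Step 12
Reactants: 17 (3R,4S)-2-iodo-4-[(4-methoxyphenyl)methoxy]hexa-1,5-dien-3-yl 2-(bromomethyl)prop-2-enoate
Product: 18 (5S,6R)-3-(bromomethyl)-6-(1-iodoethenyl)-5-[(4-methoxyphenyl)methoxy]-5,6-dihydro-2H-pyran-2-one (fragment B)
Conditions: second-generation Grubbs catalyst (7 mol%), CH2Cl2 (5 mM), 40 °C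
Reagents that add atoms: none
Why: Ring-closing metathesis between the terminal vinyl group and the acrylate closes the six-membered unsaturated lactone (C7=C11) with loss of ethene, while the hindered 1-iodoethenyl group stays inert.

Step 13
Reactants: 9 2-[(2R,3R)-3-{2-[(4-methoxyphenyl)methoxy]ethyl}-2-methyloxiran-2-yl]acetaldehyde (fragment A); 18 (5S,6R)-3-(bromomethyl)-6-(1-iodoethenyl)-5-[(4-methoxyphenyl)methoxy]-5,6-dihydro-2H-pyran-2-one (fragment B)
Product: 21 (4S,5R)-4-[(1S,2R)-2-hydroxy-3-iodo-1-[(4-methoxyphenyl)methoxy]but-3-en-1-yl]-5-{[(2R,3R)-3-{2-[(4-methoxyphenyl)methoxy]ethyl}-2-methyloxiran-2-yl]methyl}-3-methylideneoxolan-2-one, via allylzinc bromide 19 (not isolated), via six-membered lactone adduct 20 (not isolated)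
Conditions: Zn dust, THF/sat. aq. NH4Cl 2:1, 0 °C to rt; extract; then DBU (0.2 equiv), CH2Cl2, rt
Reagents that add atoms: none
Why: Zinc-mediated Barbier allylation through a Zimmerman–Traxler chair attacks C7 on the ring face opposite the cis C8–OPMB and C9–iodoethenyl groups (sets C7) with the ring-locked allyl geometry placing C8 equatorial so that the C6 carbinol forms anti to C8 (sets C6), and DBU-catalysed translactonisation then gives the less strained trans γ-lactone and releases O9–H.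

Step 14
Reactants: 21 (4S,5R)-4-[(1S,2R)-2-hydroxy-3-iodo-1-[(4-methoxyphenyl)methoxy]but-3-en-1-yl]-5-{[(2R,3R)-3-{2-[(4-methoxyphenyl)methoxy]ethyl}-2-methyloxiran-2-yl]methyl}-3-methylideneoxolan-2-one; 22 (2Z)-2-methylbut-2-enoic acid (angelic acid)
Product: 24 (1S,2R)-3-iodo-1-[(4-methoxyphenyl)methoxy]-1-[(2R,3S)-2-{[(2R,3R)-3-{2-[(4-methoxyphenyl)methoxy]ethyl}-2-methyloxiran-2-yl]methyl}-4-methylidene-5-oxooxolan-3-yl]but-3-en-2-yl (2Z)-2-methylbut-2-enoate, via angelic 2,4,6-trichlorobenzoic anhydride 23 (not isolated)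
Conditions: 2,4,6-trichlorobenzoyl chloride, Et3N, toluene, rt; then 21, 80 °C (no DMAP)
Reagents that add atoms: none
Why: Yamaguchi esterification through the preformed mixed anhydride acylates the only free hydroxyl (O9) and, run without a nucleophilic catalyst, keeps the (Z)-geometry of the angelate; no stereocentre changes.

Step 15
Reactants: 24 (1S,2R)-3-iodo-1-[(4-methoxyphenyl)methoxy]-1-[(2R,3S)-2-{[(2R,3R)-3-{2-[(4-methoxyphenyl)methoxy]ethyl}-2-methyloxiran-2-yl]methyl}-4-methylidene-5-oxooxolan-3-yl]but-3-en-2-yl (2Z)-2-methylbut-2-enoate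
Product: 25 (1S,2R)-1-hydroxy-1-[(2R,3R)-2-{[(2R,3R)-3-(2-hydroxyethyl)-2-methyloxiran-2-yl]methyl}-4-methylidene-5-oxooxolan-3-yl]-3-iodobut-3-en-2-yl (2Z)-2-methylbut-2-enoate
Conditions: DDQ (3 equiv), CH2Cl2/pH 7 phosphate buffer 10:1, 0 °C to rt
Reagents that add atoms: none
Why: Oxidative cleavage of both PMB ethers by DDQ under buffered, non-acidic conditions frees the C1 and C8 hydroxyls while the epoxide, the esters and the vinyl iodide are inert to the quinone.

Step 16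
Reactants: 25 (1S,2R)-1-hydroxy-1-[(2R,3R)-2-{[(2R,3R)-3-(2-hydroxyethyl)-2-methyloxiran-2-yl]methyl}-4-methylidene-5-oxooxolan-3-yl]-3-iodobut-3-en-2-yl (2Z)-2-methylbut-2-enoate
Product: 26 (1S,2R)-1-hydroxy-3-iodo-1-[(2R,3R)-2-{[(2R,3R)-2-methyl-3-(2-oxoethyl)oxiran-2-yl]methyl}-4-methylidene-5-oxooxolan-3-yl]but-3-en-2-yl (2Z)-2-methylbut-2-enoate
Conditions: TEMPO (0.2 equiv), PhI(OAc)2 (1.2 equiv), CH2Cl2, rt; crude aldehyde used at once
Reagents that add atoms: none
Why: The oxoammonium oxidation (TEMPO with PhI(OAc)2) is selective for the primary C1 alcohol over the hindered secondary C8 alcohol and gives the epoxy aldehyde without base.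

Step 17
Reactants: 26 (1S,2R)-1-hydroxy-3-iodo-1-[(2R,3R)-2-{[(2R,3R)-2-methyl-3-(2-oxoethyl)oxiran-2-yl]methyl}-4-methylidene-5-oxooxolan-3-yl]but-3-en-2-yl (2Z)-2-methylbut-2-enoate
Product: 28 (3R,4R,6R,7R,8S,9S)-9-angeloyloxy-3,4-epoxy-1,8-dihydroxygermacra-10(14),11(13)-dien-12,6-olide (both C1 epimers), via alkenylchromium dichloride 27 (not isolated)
Conditions: CrCl2 (10 equiv), NiCl2 (2 mol%), degassed DMSO/THF 3:1, rt, slow addition to 2 mM
Reagents that add atoms: none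
Why: Nozaki–Hiyama–Kishi macrocyclisation, in which nickel-catalysed activation of the C10–I bond and transfer to chromium give an alkenylchromium that adds only to the aldehyde under high dilution, closes the ten-membered ring; the C1 configuration is irrelevant because C1 is oxidised next.

Step 18
Reactants: 28 (3R,4R,6R,7R,8S,9S)-9-angeloyloxy-3,4-epoxy-1,8-dihydroxygermacra-10(14),11(13)-dien-12,6-olide (both C1 epimers)
Product: 29 CNP0348992.3, (3R,4R,6R,7R,8S,9S)-9-angeloyloxy-3,4-epoxy-8-hydroxy-1-oxogermacra-10(14),11(13)-dien-12,6-olide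
Conditions: activated MnO2 (20 equiv), CH2Cl2, rt
Reagents that add atoms: none
Why: Allylic oxidation with MnO2 converts both C1 epimers into the α-methylene ketone and leaves the non-allylic C8 hydroxyl, the epoxide and the Michael acceptors untouched, giving the target.

**Compound list**

1 | but-3-yn-1-ol | C#CCCO | starting material
2 | tert-butyl(but-3-yn-1-yloxy)dimethylsilane | C#CCCO[Si](C)(C)C(C)(C)C | intermediate
3 | [(1E)-4-[(tert-butyldimethylsilyl)oxy]-2-methylbut-1-en-1-yl]dimethylalumane | C[Al](C)/C=C(\C)CCO[Si](C)(C)C(C)(C)C | intermediate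
4 | lithium butyl[(1E)-4-[(tert-butyldimethylsilyl)oxy]-2-methylbut-1-en-1-yl]dimethylaluminate | [Li+].CCCC[Al-](C)(C)/C=C(\C)CCO[Si](C)(C)C(C)(C)C | intermediate
5 | (3E)-6-[(tert-butyldimethylsilyl)oxy]-4-methylhex-3-en-1-ol | OCC/C=C(\C)CCO[Si](C)(C)C(C)(C)C | intermediate
6 | tert-butyl{[(3E)-6-[(4-methoxyphenyl)methoxy]-3-methylhex-3-en-1-yl]oxy}dimethylsilane | COc1ccc(COCC/C=C(\C)CCO[Si](C)(C)C(C)(C)C)cc1 | intermediate
7 | tert-butyl{2-[(2R,3R)-3-{2-[(4-methoxyphenyl)methoxy]ethyl}-2-methyloxiran-2-yl]ethoxy}dimethylsilane | COc1ccc(COCC[C@H]2O[C@]2(C)CCO[Si](C)(C)C(C)(C)C)cc1 | intermediate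
8 | 2-[(2R,3R)-3-{2-[(4-methoxyphenyl)methoxy]ethyl}-2-methyloxiran-2-yl]ethan-1-ol | COc1ccc(COCC[C@H]2O[C@]2(C)CCO)cc1 | intermediate
9 | 2-[(2R,3R)-3-{2-[(4-methoxyphenyl)methoxy]ethyl}-2-methyloxiran-2-yl]acetaldehyde (fragment A) | COc1ccc(COCC[C@H]2O[C@]2(C)CC=O)cc1 | intermediate
10 | 2-ethenyloxirane (racemic) | C=CC1CO1 | starting material
11 | (4-methoxyphenyl)methanol | COc1ccc(CO)cc1 | starting material
12 | (2S)-2-[(4-methoxyphenyl)methoxy]but-3-en-1-ol | C=C[C@H](OCc1ccc(OC)cc1)CO | intermediate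
13 | (2S)-2-[(4-methoxyphenyl)methoxy]but-3-enal | C=C[C@H](OCc1ccc(OC)cc1)C=O | intermediate
14 | (3R,4S)-4-[(4-methoxyphenyl)methoxy]-2-(trimethylsilyl)hexa-1,5-dien-3-ol | C=C[C@H](OCc1ccc(OC)cc1)[C@@H](O)C(=C)[Si](C)(C)C | intermediate
15 | (3R,4S)-2-iodo-4-[(4-methoxyphenyl)methoxy]hexa-1,5-dien-3-ol | C=C[C@H](OCc1ccc(OC)cc1)[C@@H](O)C(I)=C | intermediate
16 | 2-(bromomethyl)prop-2-enoic acid | C=C(CBr)C(=O)O | starting material
17 | (3R,4S)-2-iodo-4-[(4-methoxyphenyl)methoxy]hexa-1,5-dien-3-yl 2-(bromomethyl)prop-2-enoate | C=C[C@H](OCc1ccc(OC)cc1)[C@@H](OC(=O)C(=C)CBr)C(I)=C | intermediate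
18 | (5S,6R)-3-(bromomethyl)-6-(1-iodoethenyl)-5-[(4-methoxyphenyl)methoxy]-5,6-dihydro-2H-pyran-2-one (fragment B) | BrCC1=C[C@H](OCc2ccc(OC)cc2)[C@H](C(I)=C)OC1=O | intermediate
19 | bromo{[(5S,6R)-6-(1-iodoethenyl)-5-[(4-methoxyphenyl)methoxy]-2-oxo-5,6-dihydro-2H-pyran-3-yl]methyl}zinc | Br[Zn]CC1=C[C@H](OCc2ccc(OC)cc2)[C@H](C(I)=C)OC1=O | intermediate
20 | (4S,5S,6R)-4-{(1R)-1-hydroxy-2-[(2R,3R)-3-{2-[(4-methoxyphenyl)methoxy]ethyl}-2-methyloxiran-2-yl]ethyl}-6-(1-iodoethenyl)-5-[(4-methoxyphenyl)methoxy]-3-methylideneoxan-2-one | C=C1C(=O)O[C@@H](C(I)=C)[C@@H](OCc2ccc(OC)cc2)[C@@H]1[C@H](O)C[C@@]3(C)O[C@@H]3CCOCc4ccc(OC)cc4 | intermediate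
21 | (4S,5R)-4-[(1S,2R)-2-hydroxy-3-iodo-1-[(4-methoxyphenyl)methoxy]but-3-en-1-yl]-5-{[(2R,3R)-3-{2-[(4-methoxyphenyl)methoxy]ethyl}-2-methyloxiran-2-yl]methyl}-3-methylideneoxolan-2-one | C=C1C(=O)O[C@H](C[C@@]2(C)O[C@@H]2CCOCc3ccc(OC)cc3)[C@H]1[C@H](OCc4ccc(OC)cc4)[C@@H](O)C(I)=C | intermediate
22 | (2Z)-2-methylbut-2-enoic acid (angelic acid) | C/C=C(/C)C(=O)O | starting material
23 | (2Z)-2-methylbut-2-enoic 2,4,6-trichlorobenzoic anhydride | C/C=C(/C)C(=O)OC(=O)c1c(Cl)cc(Cl)cc1Cl | intermediate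
24 | (1S,2R)-3-iodo-1-[(4-methoxyphenyl)methoxy]-1-[(2R,3S)-2-{[(2R,3R)-3-{2-[(4-methoxyphenyl)methoxy]ethyl}-2-methyloxiran-2-yl]methyl}-4-methylidene-5-oxooxolan-3-yl]but-3-en-2-yl (2Z)-2-methylbut-2-enoate | C=C1C(=O)O[C@H](C[C@@]2(C)O[C@@H]2CCOCc3ccc(OC)cc3)[C@H]1[C@H](OCc4ccc(OC)cc4)[C@@H](OC(=O)/C(C)=C\C)C(I)=C | intermediate
25 | (1S,2R)-1-hydroxy-1-[(2R,3R)-2-{[(2R,3R)-3-(2-hydroxyethyl)-2-methyloxiran-2-yl]methyl}-4-methylidene-5-oxooxolan-3-yl]-3-iodobut-3-en-2-yl (2Z)-2-methylbut-2-enoate | C=C1C(=O)O[C@H](C[C@@]2(C)O[C@@H]2CCO)[C@H]1[C@H](O)[C@@H](OC(=O)/C(C)=C\C)C(I)=C | intermediate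
26 | (1S,2R)-1-hydroxy-3-iodo-1-[(2R,3R)-2-{[(2R,3R)-2-methyl-3-(2-oxoethyl)oxiran-2-yl]methyl}-4-methylidene-5-oxooxolan-3-yl]but-3-en-2-yl (2Z)-2-methylbut-2-enoate | C=C1C(=O)O[C@H](C[C@@]2(C)O[C@@H]2CC=O)[C@H]1[C@H](O)[C@@H](OC(=O)/C(C)=C\C)C(I)=C | intermediate
27 | alkenylchromium dichloride of 26 (trivalent chromium in place of iodine at C10) | C=C1C(=O)O[C@H](C[C@@]2(C)O[C@@H]2CC=O)[C@H]1[C@H](O)[C@@H](OC(=O)/C(C)=C\C)C(=C)[Cr](Cl)Cl | intermediate
28 | (3R,4R,6R,7R,8S,9S)-9-angeloyloxy-3,4-epoxy-1,8-dihydroxygermacra-10(14),11(13)-dien-12,6-olide (both C1 epimers) | C=C1C(=O)O[C@@H]2C[C@@]3(C)O[C@@H]3CC(O)C(=C)[C@H](OC(=O)/C(C)=C\C)[C@@H](O)[C@@H]12 | intermediate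
29 | CNP0348992.3, (3R,4R,6R,7R,8S,9S)-9-angeloyloxy-3,4-epoxy-8-hydroxy-1-oxogermacra-10(14),11(13)-dien-12,6-olide | C=C1C(=O)O[C@@H]2C[C@@]3(C)O[C@@H]3CC(=O)C(=C)[C@H](OC(=O)/C(C)=C\C)[C@@H](O)[C@@H]12 | target

**Step count**
Total step count: 18.
Longest linear sequence: 12 steps (steps 1–6 then 13–18; the branch through steps 7–12 then 13–18 is equally long).

**Steps most likely to fail, with fallbacks**

Step 13 (Barbier coupling and translactonisation). The β,γ-epoxy aldehyde 9 can eliminate or decompose before it is trapped, and the allylzinc 19 can be protonated in the aqueous medium. Fallback: carry the alkene through the coupling and epoxidise afterwards. Set out from 6: Bu4NF removes the silyl group to give (3E)-6-[(4-methoxyphenyl)methoxy]-3-methylhex-3-en-1-ol F1, and Dess–Martin oxidation gives the much more robust (3E)-6-[(4-methoxyphenyl)methoxy]-3-methylhex-3-enal F2. Zn-Barbier coupling of F2 with 18 gives (4S,5S,6R)-4-[(1R,3E)-1-hydroxy-6-[(4-methoxyphenyl)methoxy]-3-methylhex-3-en-1-yl]-6-(1-iodoethenyl)-5-[(4-methoxyphenyl)methoxy]-3-methylideneoxan-2-one F3, which DBU converts into (4S,5R)-4-[(1S,2R)-2-hydroxy-3-iodo-1-[(4-methoxyphenyl)methoxy]but-3-en-1-yl]-5-[(2E)-5-[(4-methoxyphenyl)methoxy]-2-methylpent-2-en-1-yl]-3-methylideneoxolan-2-one F4. Shi epoxidation of the only electron-rich alkene of F4 with the same ketone then returns to the route at 21.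

Step 14 (angeloylation). The hindered O9–H reacts slowly, the angelate can isomerise to the tiglate, and the base may reopen the lactone equilibrium. Fallback: build the (Z)-enoate on the molecule instead of transferring it. Set out from 21: DCC coupling with 2-[bis(2,2,2-trifluoroethoxy)phosphoryl]propanoic acid gives (1S,2R)-3-iodo-1-[(4-methoxyphenyl)methoxy]-1-[(2R,3S)-2-{[(2R,3R)-3-{2-[(4-methoxyphenyl)methoxy]ethyl}-2-methyloxiran-2-yl]methyl}-4-methylidene-5-oxooxolan-3-yl]but-3-en-2-yl 2-[bis(2,2,2-trifluoroethoxy)phosphoryl]propanoate F5. Still–Gennari olefination of F5 with acetaldehyde (KN(SiMe3)2, 18-crown-6, THF, −78 °C) forms the (Z)-2-methylbut-2-enoate directly and returns to the route at 24.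

Step 17 (macrocyclisation). The ten-membered ring is strained, the epoxy aldehyde is sensitive, the alkenylchromium 27 carries a β-acyloxy group that could eliminate to an allene, and the free C8 hydroxyl could open the epoxide under Lewis acid. Fallback: close the same bond at the ketone oxidation level by a reductive acyl coupling. Set out from 26: Pinnick oxidation (NaClO2, NaH2PO4, 2-methylbut-2-ene) gives {(2R,3R)-3-[((2R,3R)-3-{(1S,2R)-1-hydroxy-3-iodo-2-[((2Z)-2-methylbut-2-enoyl)oxy]but-3-en-1-yl}-4-methylidene-5-oxooxolan-2-yl)methyl]-3-methyloxiran-2-yl}acetic acid F6. Treatment with 2,2'-dipyridyl disulfide and PPh3 at rt gives S-pyridin-2-yl {(2R,3R)-3-[((2R,3R)-3-{(1S,2R)-1-hydroxy-3-iodo-2-[((2Z)-2-methylbut-2-enoyl)oxy]but-3-en-1-yl}-4-methylidene-5-oxooxolan-2-yl)methyl]-3-methyloxiran-2-yl}ethanethioate F7. Nickel-catalysed intramolecular reductive coupling of the vinyl iodide with the thioester (NiBr2(MeOCH2CH2OMe), 4,4'-di-tert-butyl-2,2'-bipyridine, Zn, N,N-dimethylacetamide, high dilution) then gives the enone directly and returns to the route at 29, bypassing 28 and step 18.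

**Further compounds**

F1 | step 13 | (3E)-6-[(4-methoxyphenyl)methoxy]-3-methylhex-3-en-1-ol | COc1ccc(COCC/C=C(\C)CCO)cc1
F2 | step 13 | (3E)-6-[(4-methoxyphenyl)methoxy]-3-methylhex-3-enal | COc1ccc(COCC/C=C(\C)CC=O)cc1
F3 | step 13 | (4S,5S,6R)-4-[(1R,3E)-1-hydroxy-6-[(4-methoxyphenyl)methoxy]-3-methylhex-3-en-1-yl]-6-(1-iodoethenyl)-5-[(4-methoxyphenyl)methoxy]-3-methylideneoxan-2-one | C=C1C(=O)O[C@@H](C(I)=C)[C@@H](OCc2ccc(OC)cc2)[C@@H]1[C@H](O)C/C(C)=C/CCOCc3ccc(OC)cc3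
F4 | step 13 | (4S,5R)-4-[(1S,2R)-2-hydroxy-3-iodo-1-[(4-methoxyphenyl)methoxy]but-3-en-1-yl]-5-[(2E)-5-[(4-methoxyphenyl)methoxy]-2-methylpent-2-en-1-yl]-3-methylideneoxolan-2-one | C=C1C(=O)O[C@H](C/C(C)=C/CCOCc2ccc(OC)cc2)[C@H]1[C@H](OCc3ccc(OC)cc3)[C@@H](O)C(I)=C
F5 | step 14 | (1S,2R)-3-iodo-1-[(4-methoxyphenyl)methoxy]-1-[(2R,3S)-2-{[(2R,3R)-3-{2-[(4-methoxyphenyl)methoxy]ethyl}-2-methyloxiran-2-yl]methyl}-4-methylidene-5-oxooxolan-3-yl]but-3-en-2-yl 2-[bis(2,2,2-trifluoroethoxy)phosphoryl]propanoate | C=C1C(=O)O[C@H](C[C@@]2(C)O[C@@H]2CCOCc3ccc(OC)cc3)[C@H]1[C@H](OCc4ccc(OC)cc4)[C@@H](OC(=O)C(C)P(=O)(OCC(F)(F)F)OCC(F)(F)F)C(I)=C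
F6 | step 17 | {(2R,3R)-3-[((2R,3R)-3-{(1S,2R)-1-hydroxy-3-iodo-2-[((2Z)-2-methylbut-2-enoyl)oxy]but-3-en-1-yl}-4-methylidene-5-oxooxolan-2-yl)methyl]-3-methyloxiran-2-yl}acetic acid | C=C1C(=O)O[C@H](C[C@@]2(C)O[C@@H]2CC(=O)O)[C@H]1[C@H](O)[C@@H](OC(=O)/C(C)=C\C)C(I)=C
F7 | step 17 | S-pyridin-2-yl {(2R,3R)-3-[((2R,3R)-3-{(1S,2R)-1-hydroxy-3-iodo-2-[((2Z)-2-methylbut-2-enoyl)oxy]but-3-en-1-yl}-4-methylidene-5-oxooxolan-2-yl)methyl]-3-methyloxiran-2-yl}ethanethioate | C=C1C(=O)O[C@H](C[C@@]2(C)O[C@@H]2CC(=O)Sc3ccccn3)[C@H]1[C@H](O)[C@@H](OC(=O)/C(C)=C\C)C(I)=C
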